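**Plan**

Labdane locants are used: C1–C10 decalin, C2 ester, C4 gem-dimethyl, C8 methylidene, C9 side chain, C10 ring-fusion methyl.
- Retrosynthesis: cut the C15 methyl ester, the C2 ester (C2 inverted through its ketone), C8=CH2 (from a C8 ketone) and C9–C11 (enolate alkylation), then C7–C8 and C5–C10 together.
- Enabling feature: ring B is the union of C8–C9–C10, a 3-methylbut-2-enoyl unit (acyl carbon C8, β-carbon C10 with its methyl), and C5–C6–C7, an allyl unit, while C10 and C5 are tied through C1–C4. An open-chain (Z)-enoyl chloride that carries an allylsilane therefore closes ring A (C5–C10) and then ring B (C7–C8) in one flask.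
- Forward: (R)-epichlorohydrin (C1–C3), prenyl Grignard (C4, C5, gem-dimethyl), allylsilane (C6, C7), acetylide (C9, C10), chloroformate (C8) and methylcuprate (C10 methyl) give the chain. Bis-annulation gives the Δ6-8-ketone; then C9 alkylation, hydrogenation, methylenation, C2 inversion, acylation and ester cleavage.
- Stereochemistry: the epichlorohydrin-derived C2 oxygen (equatorial in the chair) sets C5 and C10. The Z-alkene puts the C10 methyl axial (trans fusion). C9 is set by alkylation anti to the C10 methyl, C13 comes from methyl hydrogen (R)-3-methylglutarate, and C2 is finally inverted by oxidation and equatorial hydride delivery.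

Key step: step 9

Remark on the chemistry: the SMILES is read as having the C9 side chain trans to the C10 methyl and the C2 ester cis to it (both axial on the trans-decalin); the route is built for exactly this arrangement.

**Route**

Step 1
Reactants: 1 (2R)-2-(chloromethyl)oxirane [(R)-epichlorohydrin]; 2 3-methylbut-2-en-1-ylmagnesium chloride
Product: 3 (2R)-1-chloro-4,4-dimethylhex-5-en-2-ol
Conditions: Me2C=CHCH2MgCl, THF, −40 → 0 °C; then aq. NH4Cl
Reagents that add atoms: none
Why: Allylic Grignard reagents open terminal epoxides at the CH2 terminus with allylic transposition (SE2′ delivery through the γ-carbon), which creates the C4 quaternary carbon and leaves the C2 stereocentre of 1 untouched.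

Step 2
Reactants: 3 (2R)-1-chloro-4,4-dimethylhex-5-en-2-ol
Product: 4 (2R)-2-(2,2-dimethylbut-3-en-1-yl)oxirane
Conditions: NaOH, Et2O/H2O, rt
Reagents that add atoms: none
Why: Intramolecular Williamson closure of the chlorohydrin gives the terminal epoxide without touching the stereocentre.

Step 3
Reactants: 4 (2R)-2-(2,2-dimethylbut-3-en-1-yl)oxirane; 5 allyltrimethylsilane
Product: 6 (2R)-2-[(3E)-2,2-dimethyl-5-(trimethylsilyl)pent-3-en-1-yl]oxirane
Conditions: 5 (4 equiv), second-generation Grubbs catalyst (5 mol %), CH2Cl2, 40 °C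
Reagents that add atoms: none
Why: Olefin cross-metathesis between a slowly homodimerising vinyl group on a quaternary carbon and an excess of a fast partner is selective and should give mainly the E-allylsilane.

Step 4
Reactants: 6 (2R)-2-[(3E)-2,2-dimethyl-5-(trimethylsilyl)pent-3-en-1-yl]oxirane
Product: 7 (4S,7E)-6,6-dimethyl-9-(trimethylsilyl)non-7-en-1-yn-4-ol
Conditions: LiC≡CH·H2NCH2CH2NH2, DMSO, rt
Reagents that add atoms: lithium acetylide–ethylenediamine complex, [Li]C#C.NCCN
Why: The acetylide opens the terminal epoxide at the unsubstituted carbon (SN2), giving the homopropargylic alcohol with the C2 configuration retained (the descriptor changes only through ligand priorities).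

Step 5
Reactants: 7 (4S,7E)-6,6-dimethyl-9-(trimethylsilyl)non-7-en-1-yn-4-ol
Product: 8 benzyl (4S,7E)-6,6-dimethyl-9-(trimethylsilyl)non-7-en-1-yn-4-yl carbonate
Conditions: benzyl chloroformate, pyridine, DMAP (cat.), CH2Cl2, 0 °C
Reagents that add atoms: benzyl chloroformate, O=C(Cl)OCc1ccccc1
Why: O-Acylation of the secondary alcohol gives a carbonate whose oxygen is too poorly nucleophilic to lactonise onto the later acyl chloride and which is removed by the hydrogenation of step 13.

Step 6
Reactants: 8 benzyl (4S,7E)-6,6-dimethyl-9-(trimethylsilyl)non-7-en-1-yn-4-yl carbonate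
Product: 10 prop-2-en-1-yl (5R,8E)-5-{[(benzyloxy)carbonyl]oxy}-7,7-dimethyl-10-(trimethylsilyl)dec-8-en-2-ynoate, via lithium acetylide 9 (not isolated)
Conditions: LiN(i-Pr)2, THF, −78 °C; then allyl chloroformate, −78 °C
Reagents that add atoms: allyl chloroformate, C=CCOC(=O)Cl
Why: Deprotonation of the terminal alkyne and C-acylation of the acetylide with a chloroformate gives the ynoate (same spatial arrangement at the carbinol carbon; the descriptor changes through ligand priorities).

Step 7
Reactants: 10 prop-2-en-1-yl (5R,8E)-5-{[(benzyloxy)carbonyl]oxy}-7,7-dimethyl-10-(trimethylsilyl)dec-8-en-2-ynoate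
Product: 11 prop-2-en-1-yl (2Z,5S,8E)-5-{[(benzyloxy)carbonyl]oxy}-3,7,7-trimethyl-10-(trimethylsilyl)deca-2,8-dienoate
Conditions: Me2CuLi, THF, −78 °C; then MeOH and aq. NH4Cl at −78 °C
Reagents that add atoms: lithium dimethylcuprate, [Li+].C[Cu-]C
Why: Syn carbocupration of the ynoate and protonation at low temperature (conjugate addition of a Gilman cuprate) puts the new methyl cis to the new hydrogen, so the chain is cis to the ester (Z).

Step 8
Reactants: 11 prop-2-en-1-yl (2Z,5S,8E)-5-{[(benzyloxy)carbonyl]oxy}-3,7,7-trimethyl-10-(trimethylsilyl)deca-2,8-dienoate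
Product: 12 (2Z,5S,8E)-5-{[(benzyloxy)carbonyl]oxy}-3,7,7-trimethyl-10-(trimethylsilyl)deca-2,8-dienoic acid
Conditions: Pd(PPh3)4 (3 mol %), morpholine, THF, rt
Reagents that add atoms: none
Why: Palladium-catalysed allyl transfer to morpholine (Tsuji–Trost deallylation) frees the acid under neutral conditions that spare the carbonate, the allylsilane and the Z-alkene.

Step 9
Reactants: 12 (2Z,5S,8E)-5-{[(benzyloxy)carbonyl]oxy}-3,7,7-trimethyl-10-(trimethylsilyl)deca-2,8-dienoic acid
Product: 16 benzyl (2R,4aR,8aS)-4,4,8a-trimethyl-7-oxo-1,2,3,4,4a,7,8,8a-octahydronaphthalen-2-yl carbonate, via acid chloride 13 (not isolated), via ketene 14 (not isolated), via β-chloro ketone 15 (not isolated)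
Conditions: Me2C=C(Cl)NMe2 (1.1 equiv), CH2Cl2, 0 °C; then slow addition to TiCl4 (3 equiv), CH2Cl2 (0.005 M), −78 → 0 °C; then DBU, 0 °C → rt
Reagents that add atoms: none
Why: Proposed new method: TiCl4 activates acid chloride 13 as an acylium-like species, the γ-carbon of the tethered allylsilane adds to its β-carbon (C10) with loss of Me3SiCl to give ketene 14, and the Lewis acid-bound ketene (an acylium equivalent) is then attacked at C8 by the terminal carbon (C7) of the vinyl group just formed; chloride capture at C6 gives 15 and DBU removes HCl (E1cB) to the conjugated enone. The closest known reaction types are the intramolecular Hosomi–Sakurai cyclisation of allylsilanes onto enones and the Lewis acid-mediated cyclisation of hex-5-enoyl chlorides to cyclohex-2-enones; their union as a formal [3+3] bis-annulation is not known. Ring A closes 6-exo-trig (conjugate addition, acceptor C=C exocyclic) and ring B closes 6-endo-trig (Markovnikov cation–olefin acylation). C5 and C10 are both set in the first closure through a chair in which the C2 carbonate is equatorial (it would otherwise be 1,3-diaxial to two methyl groups, so the epichlorohydrin-derived centre fixes the absolute sense), the C5 vinyl-to-be is equatorial, and the Z-enoyl geometry forces the ring chain away from the cis acyl group by allylic 1,3-strain, which places C9 equatorial and the C10 methyl axial; the two trans-diequatorial arms can then only close to the trans-decalin. The step needs conjugate instead of carbonyl attack by the allylsilane and intra- instead of intermolecular acylation, secured by ring size (six against eight) and high dilution, and conjugation-directed elimination, secured by the acidity of the C7 hydrogens next to the new ketone.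

Step 10
Reactants: 17 (3R)-5-methoxy-3-methyl-5-oxopentanoic acid [methyl hydrogen (R)-3-methylglutarate]
Product: 19 (4S)-4-methyloxan-2-one, via hydroxy acid 18 (not isolated)
Conditions: LiBH4, THF, 0 °C → rt; then 3 M HCl, rt
Reagents that add atoms: none
Why: LiBH4 reduces the ester but not the lithium carboxylate, and acidification lactonises the hydroxy acid, so the ester arm of 17 becomes the alcohol arm while the stereocentre is untouched.

Step 11
Reactants: 19 (4S)-4-methyloxan-2-one
Product: 21 methyl (3R)-5-iodo-3-methylpentanoate, via silyl ester 20 (not isolated)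
Conditions: Me3SiI, CH2Cl2, rt; then MeOH, rt
Reagents that add atoms: iodotrimethylsilane, C[Si](C)(C)I; methanol, CO
Why: Iodide opens the O-silylated lactone by SN2 attack at the O–CH2 carbon and methanol converts the silyl ester into the methyl ester.

Step 12
Reactants: 16 benzyl (2R,4aR,8aS)-4,4,8a-trimethyl-7-oxo-1,2,3,4,4a,7,8,8a-octahydronaphthalen-2-yl carbonate; 21 methyl (3R)-5-iodo-3-methylpentanoate
Product: 23 methyl (3S)-5-[(1R,4aR,7R,8aR)-7-{[(benzyloxy)carbonyl]oxy}-5,5,8a-trimethyl-2-oxo-1,2,4a,5,6,7,8,8a-octahydronaphthalen-1-yl]-3-methylpentanoate, via lithium dienolate 22 (not isolated)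
Conditions: LiN(i-Pr)2, THF, −78 °C; then 21, DMPU, −78 → −20 °C
Reagents that add atoms: none
Why: Kinetic α′-deprotonation of the enone gives the cross-conjugated dienolate, which is alkylated (SN2) at C9 on the face opposite the axial C10 methyl, so the side chain enters trans to that methyl.

Step 13
Reactants: 23 methyl (3S)-5-[(1R,4aR,7R,8aR)-7-{[(benzyloxy)carbonyl]oxy}-5,5,8a-trimethyl-2-oxo-1,2,4a,5,6,7,8,8a-octahydronaphthalen-1-yl]-3-methylpentanoate
Product: 24 methyl (3S)-5-[(1R,4aR,7R,8aR)-7-hydroxy-5,5,8a-trimethyl-2-oxodecahydronaphthalen-1-yl]-3-methylpentanoate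
Conditions: H2 (1 atm), 10% Pd/C, EtOAc, rt
Reagents that add atoms: none
Why: Heterogeneous hydrogenation saturates the enone C=C and hydrogenolyses the benzyl carbonate (toluene and CO2 are lost) under neutral conditions that should not epimerise C9.

Step 14
Reactants: 24 methyl (3S)-5-[(1R,4aR,7R,8aR)-7-hydroxy-5,5,8a-trimethyl-2-oxodecahydronaphthalen-1-yl]-3-methylpentanoate
Product: 25 methyl (3S)-5-[(1S,4aR,7R,8aR)-7-hydroxy-5,5,8a-trimethyl-2-methylidenedecahydronaphthalen-1-yl]-3-methylpentanoate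
Conditions: Zn, CH2Br2, TiCl4, THF/CH2Cl2, 0 °C → rt
Reagents that add atoms: dibromomethane, BrCBr
Why: Lombardo methylenation uses a non-basic gem-dimetallic reagent that converts the hindered, epimerisable ketone into the exocyclic alkene without enolisation and leaves the ester alone.

Step 15
Reactants: 25 methyl (3S)-5-[(1S,4aR,7R,8aR)-7-hydroxy-5,5,8a-trimethyl-2-methylidenedecahydronaphthalen-1-yl]-3-methylpentanoate
Product: 26 methyl (3S)-3-methyl-5-[(1S,4aR,8aR)-5,5,8a-trimethyl-2-methylidene-7-oxodecahydronaphthalen-1-yl]pentanoate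
Conditions: Dess–Martin periodinane, NaHCO3, CH2Cl2, rt
Reagents that add atoms: none
Why: Dess–Martin oxidation converts the equatorial C2 alcohol, which has served as the control element, into the ketone.

Step 16
Reactants: 26 methyl (3S)-3-methyl-5-[(1S,4aR,8aR)-5,5,8a-trimethyl-2-methylidene-7-oxodecahydronaphthalen-1-yl]pentanoate
Product: 27 methyl (3S)-5-[(1S,4aR,7S,8aR)-7-hydroxy-5,5,8a-trimethyl-2-methylidenedecahydronaphthalen-1-yl]-3-methylpentanoate
Conditions: LiBH(s-Bu)3, THF, −78 °C; then aq. NH4Cl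
Reagents that add atoms: none
Why: The bulky hydride attacks the C2 ketone from the equatorial direction, away from the two syn-axial methyl groups at C4 and C10, which gives the axial alcohol cis to the C10 methyl.

Step 17
Reactants: 27 methyl (3S)-5-[(1S,4aR,7S,8aR)-7-hydroxy-5,5,8a-trimethyl-2-methylidenedecahydronaphthalen-1-yl]-3-methylpentanoate; 28 3-methylbutanoyl chloride
Product: 29 methyl (3S)-3-methyl-5-[(1S,4aR,7S,8aR)-5,5,8a-trimethyl-2-methylidene-7-[(3-methylbutanoyl)oxy]decahydronaphthalen-1-yl]pentanoate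
Conditions: 28, DMAP, pyridine, CH2Cl2, 40 °C
Reagents that add atoms: none
Why: DMAP-catalysed acylation of the hindered axial alcohol with the acid chloride proceeds with retention at C2.

Step 18
Reactants: 29 methyl (3S)-3-methyl-5-[(1S,4aR,7S,8aR)-5,5,8a-trimethyl-2-methylidene-7-[(3-methylbutanoyl)oxy]decahydronaphthalen-1-yl]pentanoate
Product: 30 (3S)-3-methyl-5-[(1S,4aR,7S,8aR)-5,5,8a-trimethyl-2-methylidene-7-[(3-methylbutanoyl)oxy]decahydronaphthalen-1-yl]pentanoic acid
Conditions: Me3SnOH, ClCH2CH2Cl, 80 °C; then 5% aq. HCl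
Reagents that add atoms: trimethyltin hydroxide, C[Sn](C)(C)O
Why: Me3SnOH cleaves the unhindered methyl ester through its tin carboxylate and should leave the hindered secondary 3-methylbutanoate and the exocyclic alkene untouched.

**Compound list**

1 | (2R)-2-(chloromethyl)oxirane | ClC[C@H]1CO1 | starting material
2 | 3-methylbut-2-en-1-ylmagnesium chloride | CC(C)=CC[Mg]Cl | starting material
3 | (2R)-1-chloro-4,4-dimethylhex-5-en-2-ol | ClC[C@H](O)CC(C)(C)C=C | intermediate
4 | (2R)-2-(2,2-dimethylbut-3-en-1-yl)oxirane | C1O[C@@H]1CC(C)(C)C=C | intermediate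
5 | allyltrimethylsilane | C=CC[Si](C)(C)C | starting material
6 | (2R)-2-[(3E)-2,2-dimethyl-5-(trimethylsilyl)pent-3-en-1-yl]oxirane | C1O[C@@H]1CC(C)(C)/C=C/C[Si](C)(C)C | intermediate
7 | (4S,7E)-6,6-dimethyl-9-(trimethylsilyl)non-7-en-1-yn-4-ol | C#CC[C@H](O)CC(C)(C)/C=C/C[Si](C)(C)C | intermediate
8 | benzyl (4S,7E)-6,6-dimethyl-9-(trimethylsilyl)non-7-en-1-yn-4-yl carbonate | C#CC[C@H](OC(=O)OCc1ccccc1)CC(C)(C)/C=C/C[Si](C)(C)C | intermediate
9 | C1-lithio derivative (lithium acetylide) of 8 | [Li]C#CC[C@H](OC(=O)OCc1ccccc1)CC(C)(C)/C=C/C[Si](C)(C)C | intermediate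
10 | prop-2-en-1-yl (5R,8E)-5-{[(benzyloxy)carbonyl]oxy}-7,7-dimethyl-10-(trimethylsilyl)dec-8-en-2-ynoate | C=CCOC(=O)C#CC[C@H](OC(=O)OCc1ccccc1)CC(C)(C)/C=C/C[Si](C)(C)C | intermediate
11 | prop-2-en-1-yl (2Z,5S,8E)-5-{[(benzyloxy)carbonyl]oxy}-3,7,7-trimethyl-10-(trimethylsilyl)deca-2,8-dienoate | C=CCOC(=O)/C=C(/C)C[C@H](OC(=O)OCc1ccccc1)CC(C)(C)/C=C/C[Si](C)(C)C | intermediate
12 | (2Z,5S,8E)-5-{[(benzyloxy)carbonyl]oxy}-3,7,7-trimethyl-10-(trimethylsilyl)deca-2,8-dienoic acid | OC(=O)/C=C(/C)C[C@H](OC(=O)OCc1ccccc1)CC(C)(C)/C=C/C[Si](C)(C)C | intermediate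
13 | (2Z,5S,8E)-5-{[(benzyloxy)carbonyl]oxy}-3,7,7-trimethyl-10-(trimethylsilyl)deca-2,8-dienoyl chloride | ClC(=O)/C=C(/C)C[C@H](OC(=O)OCc1ccccc1)CC(C)(C)/C=C/C[Si](C)(C)C | intermediate
14 | benzyl (1R,3R,4R)-4-ethenyl-3,5,5-trimethyl-3-(2-oxoethenyl)cyclohexyl carbonate (ketene) | C=C[C@@H]1C(C)(C)C[C@@H](OC(=O)OCc2ccccc2)C[C@@]1(C)C=C=O | intermediate
15 | benzyl (2R,4aR,8aS)-5-chloro-4,4,8a-trimethyl-7-oxodecahydronaphthalen-2-yl carbonate (either configuration at the chlorine-bearing carbon) | O=C1CC(Cl)[C@@H]2C(C)(C)C[C@@H](OC(=O)OCc3ccccc3)C[C@@]2(C)C1 | intermediate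
16 | benzyl (2R,4aR,8aS)-4,4,8a-trimethyl-7-oxo-1,2,3,4,4a,7,8,8a-octahydronaphthalen-2-yl carbonate | O=C1C=C[C@@H]2C(C)(C)C[C@@H](OC(=O)OCc3ccccc3)C[C@@]2(C)C1 | intermediate
17 | (3R)-5-methoxy-3-methyl-5-oxopentanoic acid | OC(=O)C[C@@H](C)CC(=O)OC | starting material
18 | (3S)-5-hydroxy-3-methylpentanoic acid | OC(=O)C[C@@H](C)CCO | intermediate
19 | (4S)-4-methyloxan-2-one | O=C1C[C@@H](C)CCO1 | intermediate
20 | trimethylsilyl (3R)-5-iodo-3-methylpentanoate | ICC[C@H](C)CC(=O)O[Si](C)(C)C | intermediate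
21 | methyl (3R)-5-iodo-3-methylpentanoate | ICC[C@H](C)CC(=O)OC | intermediate
22 | lithium dienolate of 16 (C8–O–Li, C8=C9 and C6=C7) | [Li]OC=1C=C[C@@H]2C(C)(C)C[C@@H](OC(=O)OCc3ccccc3)C[C@@]2(C)C=1 | intermediate
23 | methyl (3S)-5-[(1R,4aR,7R,8aR)-7-{[(benzyloxy)carbonyl]oxy}-5,5,8a-trimethyl-2-oxo-1,2,4a,5,6,7,8,8a-octahydronaphthalen-1-yl]-3-methylpentanoate | O=C1C=C[C@@H]2C(C)(C)C[C@@H](OC(=O)OCc3ccccc3)C[C@@]2(C)[C@H]1CC[C@H](C)CC(=O)OC | intermediate
24 | methyl (3S)-5-[(1R,4aR,7R,8aR)-7-hydroxy-5,5,8a-trimethyl-2-oxodecahydronaphthalen-1-yl]-3-methylpentanoate | O=C1CC[C@@H]2C(C)(C)C[C@@H](O)C[C@@]2(C)[C@H]1CC[C@H](C)CC(=O)OC | intermediate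
25 | methyl (3S)-5-[(1S,4aR,7R,8aR)-7-hydroxy-5,5,8a-trimethyl-2-methylidenedecahydronaphthalen-1-yl]-3-methylpentanoate | C=C1CC[C@@H]2C(C)(C)C[C@@H](O)C[C@@]2(C)[C@H]1CC[C@H](C)CC(=O)OC | intermediate
26 | methyl (3S)-3-methyl-5-[(1S,4aR,8aR)-5,5,8a-trimethyl-2-methylidene-7-oxodecahydronaphthalen-1-yl]pentanoate | C=C1CC[C@@H]2C(C)(C)CC(=O)C[C@@]2(C)[C@H]1CC[C@H](C)CC(=O)OC | intermediate
27 | methyl (3S)-5-[(1S,4aR,7S,8aR)-7-hydroxy-5,5,8a-trimethyl-2-methylidenedecahydronaphthalen-1-yl]-3-methylpentanoate | C=C1CC[C@@H]2C(C)(C)C[C@H](O)C[C@@]2(C)[C@H]1CC[C@H](C)CC(=O)OC | intermediate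
28 | 3-methylbutanoyl chloride | CC(C)CC(=O)Cl | starting material
29 | methyl (3S)-3-methyl-5-[(1S,4aR,7S,8aR)-5,5,8a-trimethyl-2-methylidene-7-[(3-methylbutanoyl)oxy]decahydronaphthalen-1-yl]pentanoate | C=C1CC[C@@H]2C(C)(C)C[C@H](OC(=O)CC(C)C)C[C@@]2(C)[C@H]1CC[C@H](C)CC(=O)OC | intermediate
30 | (3S)-3-methyl-5-[(1S,4aR,7S,8aR)-5,5,8a-trimethyl-2-methylidene-7-[(3-methylbutanoyl)oxy]decahydronaphthalen-1-yl]pentanoic acid | C=C1CC[C@@H]2C(C)(C)C[C@H](OC(=O)CC(C)C)C[C@@]2(C)[C@H]1CC[C@H](C)CC(=O)O | target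

**Step count and risks**

Total step count: 18. Longest linear sequence: 16 (steps 1–9 and 12–18); steps 10–11 make the side-chain iodide.

The three steps most likely to fail:

1. Step 9 (proposed new method). What may go wrong: erosion of the ring-fusion selectivity through the competing chair with the acyl-bearing carbon axial, double-bond isomerisation of the enoyl chloride before cyclisation, intermolecular acylation, hydride shift in the cationic second closure, or Lewis-acid loss of the benzyl carbonate. The fallback is stepwise, uses known reaction types, sets out from 12 and comes back at 16. Acid 12 is converted into 13 as before and reduced with LiAlH(Ot-Bu)3 at −78 °C to the enal benzyl (2Z,5S,8E)-3,7,7-trimethyl-1-oxo-10-(trimethylsilyl)deca-2,8-dien-5-yl carbonate F1. The established intramolecular Hosomi–Sakurai conjugate addition (TiCl4, CH2Cl2, −78 °C) closes ring A to the aldehyde benzyl (1R,3S,4R)-4-ethenyl-3,5,5-trimethyl-3-(2-oxoethyl)cyclohexyl carbonate F2. Pinnick oxidation (NaClO2, NaH2PO4, 2-methylbut-2-ene) gives [(1S,2R,5R)-5-{[(benzyloxy)carbonyl]oxy}-2-ethenyl-1,3,3-trimethylcyclohexyl]acetic acid F3. Oxalyl chloride gives [(1S,2R,5R)-5-{[(benzyloxy)carbonyl]oxy}-2-ethenyl-1,3,3-trimethylcyclohexyl]acetyl chloride F4. The classical SnCl4-mediated olefin acylation closes ring B to 15, and DBU gives 16.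

2. Step 12. What may go wrong: slow C-alkylation of the hindered dienolate next to the quaternary carbon by an unactivated primary iodide, so that proton transfer, O-alkylation or elimination of HI from the iodide takes over. The fallback replaces alkylation by aldol addition and deoxygenation; it sets out from 16 and 21 and comes back at 23. Iodide 21 is oxidised (DMSO, NaHCO3, Kornblum oxidation) to methyl (3S)-3-methyl-5-oxopentanoate F5. Dienolate 22 adds to F5, again anti to the C10 methyl, to give the aldol adduct methyl (3S)-5-[(4aR,7R,8aR)-7-{[(benzyloxy)carbonyl]oxy}-5,5,8a-trimethyl-2-oxo-1,2,4a,5,6,7,8,8a-octahydronaphthalen-1-yl]-5-hydroxy-3-methylpentanoate F6 (side chain β at ring carbon 1, carbinol epimers). 1,1′-Thiocarbonyldiimidazole converts F6 into its O-(imidazol-1-ylthiocarbonyl) derivative F7, and Bu3SnH/AIBN (Barton–McCombie deoxygenation) gives 23.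

3. Step 1. What may go wrong: attack through the primary (α) carbon of the allylic Grignard reagent, or opening of the epoxide by chloride. The fallback builds the quaternary carbon with a nitrile anion whose regiochemistry is unambiguous; it sets out from 1 and comes back at 4. Epoxide 1 is opened by lithiated 2-methylpropanenitrile (LiN(i-Pr)2, THF, −78 °C) to (4R)-5-chloro-4-hydroxy-2,2-dimethylpentanenitrile F8. NaOH closes F8 to 2,2-dimethyl-3-[(2R)-oxiran-2-yl]propanenitrile F9. (i-Bu)2AlH at −78 °C gives 2,2-dimethyl-3-[(2R)-oxiran-2-yl]propanal F10, and Ph3P=CH2 (Wittig methylenation) gives 4.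

Further compounds
F1 | step 9 | benzyl (2Z,5S,8E)-3,7,7-trimethyl-1-oxo-10-(trimethylsilyl)deca-2,8-dien-5-yl carbonate | O=C/C=C(/C)C[C@H](OC(=O)OCc1ccccc1)CC(C)(C)/C=C/C[Si](C)(C)C
F2 | step 9 | benzyl (1R,3S,4R)-4-ethenyl-3,5,5-trimethyl-3-(2-oxoethyl)cyclohexyl carbonate | C=C[C@@H]1C(C)(C)C[C@@H](OC(=O)OCc2ccccc2)C[C@@]1(C)CC=O
F3 | step 9 | [(1S,2R,5R)-5-{[(benzyloxy)carbonyl]oxy}-2-ethenyl-1,3,3-trimethylcyclohexyl]acetic acid | C=C[C@@H]1C(C)(C)C[C@@H](OC(=O)OCc2ccccc2)C[C@@]1(C)CC(=O)O
F4 | step 9 | [(1S,2R,5R)-5-{[(benzyloxy)carbonyl]oxy}-2-ethenyl-1,3,3-trimethylcyclohexyl]acetyl chloride | C=C[C@@H]1C(C)(C)C[C@@H](OC(=O)OCc2ccccc2)C[C@@]1(C)CC(=O)Cl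
F5 | step 12 | methyl (3S)-3-methyl-5-oxopentanoate | O=CC[C@H](C)CC(=O)OC
F6 | step 12 | methyl (3S)-5-[(4aR,7R,8aR)-7-{[(benzyloxy)carbonyl]oxy}-5,5,8a-trimethyl-2-oxo-1,2,4a,5,6,7,8,8a-octahydronaphthalen-1-yl]-5-hydroxy-3-methylpentanoate (side chain β at ring carbon 1, carbinol epimers) | O=C1C=C[C@@H]2C(C)(C)C[C@@H](OC(=O)OCc3ccccc3)C[C@@]2(C)[C@H]1C(O)C[C@H](C)CC(=O)OC
F7 | step 12 | O-(imidazol-1-ylthiocarbonyl) derivative of F6 | O=C1C=C[C@@H]2C(C)(C)C[C@@H](OC(=O)OCc3ccccc3)C[C@@]2(C)[C@H]1C(OC(=S)n4ccnc4)C[C@H](C)CC(=O)OC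
F8 | step 1 | (4R)-5-chloro-4-hydroxy-2,2-dimethylpentanenitrile | ClC[C@H](O)CC(C)(C)C#N
F9 | step 1 | 2,2-dimethyl-3-[(2R)-oxiran-2-yl]propanenitrile | C1O[C@@H]1CC(C)(C)C#N
F10 | step 1 | 2,2-dimethyl-3-[(2R)-oxiran-2-yl]propanal | C1O[C@@H]1CC(C)(C)C=O
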